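| setting | teal | blue | flask |
|---|---|---|---|
| left-handed substrate | 0.025 M | 0.038 M | 0.050 M |
| right-handed substrate | 0.025 M | 0.038 M | 0.050 M |
| reagent | 2.2 equiv | 2.2 equiv | 2.20 equiv |
| racemization catalyst | 2 mol% | 2 mol% | 2 mol% |
| remark | run made earlier | run made earlier |  |
| time |  |  | 10 d |

| run | time / d | left-handed product / % | right-handed product / % | left-handed substrate / % |
|---|---|---|---|---|
| teal | 1.04 | 4.6 | 0 | 46.1 |
| teal | 3.00 | 12.1 | 2.0 | 41.5 |
| teal | 5.00 | 19.3 | 2.6 | 37.6 |
| teal | 8.00 | 27.1 | 3.7 | 32.7 |
| blue | 1.04 | 7.6 | 0.9 | 45.1 |
| blue | 3.00 | 17.3 | 2.1 | 39.3 |
| blue | 5.00 | 26.1 | 3.7 | 33.8 |
| blue | 8.00 | 35.3 | 5.9 | 28.9 |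

(scatter of a reading: 0.5 percentage points)

* left-handed product and right-handed product together, in percent of the left-handed substrate and right-handed substrate charged together, at 10 d
* excess of left-handed product over right-handed product in the product at 10 d
* whether the exchange between left-handed substrate and right-handed substrate keeps pace with the reaction: how far the product's excess at 10 d gets from its value without exchange to its value with instant exchange (above 80% keeps pace, below 20% hardly takes part, else lags behind)

- reagent is single-handed; left-handed substrate and right-handed substrate are mirror images of each other, charged as a racemate, each of them at the stated concentration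
- the earlier runs were read with a standard deviation of 0.5 percentage points
- an excess is the difference of the two amounts in percent of their sum
- an excess is below zero if the other one leads
- the handed part of reagent does not stay in what it makes, so the products of the two hands are mirror images too

The reagent has two rate constants, one for each substrate, and I want their ratio from these runs. Pooling teal and blue at 5.00 d, I read left-handed product over right-handed product as 7.21. Left-handed substrate over right-handed substrate, the latter by balance of the charge, is 0.928, and at 8.00 d it reads 0.928. The ratio of the two rates is the constants' ratio times the substrate ratio, and I take the product ratio read here as an estimate of that rate ratio, so I get 7.76, the selectivity factor: the left-handed substrate's constant over the right-handed substrate's. Each reading carries 0.5 percentage points, so the factor is a reading too.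

Now the two extremes. With instant exchange the substrates stay equal, and the excess is the factor less one over the factor plus one, 77.2%. Without exchange, the fraction of left-handed substrate remaining equals the fraction of right-handed substrate remaining raised to that factor. Taking as my trial point a quarter of the left-handed substrate remaining, 0.836 of the right-handed remains, and at 45.7% conversion the excess is 64.2%.

At that conversion the extreme has a substrate ratio of 0.299; the pooled runs have less converted, 36.0% at 8.00 d, and their ratio reads far above it. If the flask holds their ratio, I expect 75.6%, which is 88.1% of the way, above 80%: the exchange keeps pace.

The forecast says 57.5% product, excess 75%, keeps pace, with exchange “rising with catalyst concentration”. Its excess stands slightly below mine; for the yield I have no reckoning of my own.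

The flask gives 53.0% product and excess 75.4%; the exchange keeps pace, 88% of the way.

    2 racemization catalyst → spent catalyst B (k = 0.0187 M⁻¹ s⁻¹)
    2 racemization catalyst ⇌ resting dimer, settled at all times (K = 2400 M⁻¹)
    racemization catalyst → spent catalyst A (k = 3.74 × 10⁻⁶ s⁻¹)
    reagent + left-handed substrate → left-handed product (k = 2.08 × 10⁻⁵ M⁻¹ s⁻¹)
    reagent + right-handed substrate → right-handed product (k = 2.70 × 10⁻⁶ M⁻¹ s⁻¹)
    left-handed substrate + racemization catalyst ⇌ right-handed substrate + racemization catalyst, rate k6*[racemization catalyst]*[left-handed substrate] forward; the back reaction follows from the equilibrium constant (k = 0.0951 M⁻¹ s⁻¹)

The flask's substrate ratio reads 0.918 at 5.00 d and 0.798 at 10.0 d, while racemization catalyst goes from 6.95% to 1.36% of its charge. Times the factor, the later ratio gives 6.19 for the two rates at that moment, less than the 7.13 gathered in the flask's product. The same flask charged with 0.550 equiv of reagent ends at a substrate ratio of 0.954, so the factor gives an excess of 76.2%, and that flask gives 76.6%.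

Readings and results are calculated for an exercise; noise was put on by code.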